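**Remarks before the sections**

- Atom labels: the carbons of the target are labelled along the acyclic chain from which the rings derive, and the labels are kept for all intermediates. C1 is the carboxyl carbon; C2 the quaternary carbon bearing CH3 and CO2H; C3 the ring-fusion CH next to C2; C4 the ring carbon bearing ethyl; C5 the ring =CH; C6 the CH(CH3); C7 the second ring-fusion CH; C8 the =C(CH3); C9 the =CH; C10 the quaternary carbon bearing CH3 and the dienyl arm C11–C14 (C14 carries the phenyl group).
- Assumption: compounds 1, 11, 17 and 20 are taken as commercial materials.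
- The stereodescriptors in the names were assigned by hand from the CIP rules; the SMILES strings are the authoritative statement of configuration.

## Analysis of the target

The target is a trans-fused bicyclo[4.3.0]nona-2,7-diene: ring A is the cyclopentene C3–C4(Et)=C5–C6(Me)–C7 and ring B the cyclohexene C7–C8(Me)=C9–C10–C2–C3, with the C1 carboxyl on C2 and an (E,E)-4-phenylbutadienyl arm (C11–C14) on C10. It carries five contiguous stereocenters (C6, C7, C3, C2, C10), of which C2 and C10 are vicinal quaternary carbons; their methyl groups are cis, the carboxyl and the dienyl arm share the other face, H3 is cis to the carboxyl and trans to H7, and the C6 methyl is cis to H7. The sensitive groups are the styryl-diene arm (acid, radicals, light), the two trisubstituted ring alkenes, of which C4=C5 lies γ,δ to the acid and would lactonise under strong protic acid, and a neopentyl-type carboxyl that nucleophiles reach only with difficulty. The difficulty lies in the two adjacent quaternary centers inside a strained trans-fused hydrindadiene and in relating them to C6, with no heteroatom on the skeleton to hold on to. The feature that invites the strategy is ring B: its only double bond, C8=C9, is flanked by C7 and C10, while its other two ring atoms, C2 and C3, are the α and β carbons of the C1 acid, which is the retron of a [4+2] addition of an (E,E)-diene C7–C10 to an (E)-2-methyl-2-enoic acid C2=C3. The three ring A atoms C4=C5–C6 then become the tether, and unfolding gives a linear 2,4,7,9,11,13-hexaenoic acid with a regular methyl/ethyl branching pattern and C6 as its only stereocenter, the kind of chain a polyketide synthase would hand over to a cycloaddition. The chosen key step copies this presumed biosynthesis.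

## Retrosynthetic reasoning

**26 to 24.** Only the O–CH3 bond of the ester is cut. The methyl ester is kept through the cycloaddition because it activates the dienophile and masks the acid during the organometallic steps. The forward step must cleave an ester whose carbonyl is flanked by two quaternary carbons, so it has to attack the methyl carbon and not the carbonyl.

**24 to 23.** The bonds C3–C7 and C2–C10 are cut. This opens ring B and ring A together and removes four stereocenters (C2, C3, C7, C10). It is the only cut that takes out both quaternary carbons at once and turns their configuration into alkene geometry: (2E) for C2/C3 and (7E,9E) for C7/C10. The tether is kept unsaturated, with a (4Z) alkene, so that the cycloadduct emerges with the C4=C5 double bond already in place and no adjustment of ring A is needed afterwards. The forward reaction has to proceed through the ester-endo arrangement (trans fusion) on the diene face dictated by C6.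

**23 to 19 and 21.** The sp2–sp2 bond C8–C9 and the C10–CH3 bond are cut. This separates the sensitive phenyl-capped polyene into a small dienyne (21) and leaves the stereocenter with the dienoate in vinyl iodide 19. A cut at C9=C10 by olefination would give E/Z mixtures at a trisubstituted alkene. The forward step must add methyl and metal syn across the alkyne, which fixes (9E), and couple with retention at both alkene carbons.

**19 to 16 and 17, and 15 to 10 and 13.** The C2=C3 bond is cut to a Wittig pair (enal from 16, stabilised ylide 17), and the C4=C5 bond to aldehyde 10 and phosphonate 13. The (4Z) trisubstituted alkene is the geometry that lets C3 reach C7, and it is the less stable isomer, so the forward olefination must be kinetically Z-selective (Still–Gennari variant).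

**10 back to 1.** C6 is taken from the chiral pool: its two arms, C5 and C7, are the two differentiated termini of hydroxy ester 1. The C7=C8 vinyl iodide is traced to methylalkyne 6 (hydrozirconation, iodination) and the alkyne to aldehyde 3 (Corey–Fuchs). The alkyne arm is built first from the configurationally robust aldehyde 3; the labile β,γ-unsaturated aldehyde 10 is made last and used at once.

**21 to 20 and 13 to 11.** The dienyne is cut by one carbon to dienal 20 (Colvin homologation); phosphonate 13 is cut at its ethyl group to the parent phosphonoacetate 11.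

## Alternatives that were turned down

**Alternative 1:** the textbook cyclohexene disconnection, an intermolecular Diels–Alder reaction for ring B followed by ring-closing metathesis for ring A.
- Disconnection: C3–C7 and C2–C10 between two separate partners, then C4=C5.
- Forward: pentaene A1 and the cross-conjugated ester A2 would give cyclohexene A3, and metathesis of its two vinyl groups (second-generation Grubbs catalyst) would give 24.
- Why turned down: a bimolecular cycloaddition that joins a fully substituted diene terminus to a trisubstituted, weakly activated ester and creates two adjacent quaternary carbons has a very unfavourable rate. A2 is itself a 2-substituted 1,3-diene and would rather dimerise. Without a tether, C6 distinguishes the diene faces only by methyl against vinyl, and nothing fixes endo against exo, so four stereocenters would be left to chance.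

**Alternative 2:** intramolecular Diels–Alder reaction through a saturated tether with a ketone at C5, followed by conversion of the ketone into the C4=C5 alkene.
- Disconnection: the same two ring B bonds, but ring A is delivered as a cyclopentanone.
- Forward: keto triene A4 would cyclise to hydrindanone A5, and regioselective enolisation towards C4, enol sulfonate formation and reductive cleavage would follow.
- Why turned down: A4 needs a second stereocenter (C4) that is built only to be destroyed, and both C4 and C6 are α to the ketone and epimerisable; since C6 is the only controller of the cycloaddition, its lability is a direct threat. The hydrindanone has two tertiary α-carbons (C4 and C6), so the enolisation that must place the alkene has no clear regiochemical bias. At least three extra steps are spent on a double bond that the chosen route gets for nothing.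

**Alternative 3:** Ireland–Claisen ring contraction, a [3,3] rearrangement that forms C2–C10 and transfers a carbinol stereocenter at C8 to both quaternary carbons.
- Disconnection: C2–C10, with ring B made from a six-membered lactone fused to ring A.
- Forward: bicyclic lactone A6 would be converted into silyl ketene acetal A7, which would rearrange to the silyl ester of 26.
- Why turned down: inside a six-membered lactone the shift must pass through a boat-like, bicyclo[2.2.2]octane-shaped transition state in which C2 and C8 are the bridgeheads and C3–C7 is a nearly eclipsed two-atom bridge. A trans-fused cyclopentene on that bridge would need a torsion angle near 120°, which it cannot reach. Only the cis-fused lactone could rearrange, and it would give the wrong ring fusion. A6 also already contains four stereocenters, so the precursor is hardly simpler than the product.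

Key step: step 14

## Route

Step 1
Reactants: 1 methyl (R)-3-hydroxy-2-methylpropanoate
Product: 2 methyl (R)-3-[(tert-butyldimethylsilyl)oxy]-2-methylpropanoate
Conditions: TBSCl, imidazole, DMF, 0 °C to rt
Reagents that add atoms: tert-butyldimethylsilyl chloride, CC(C)(C)[Si](C)(C)Cl
Why: Silylation of the primary alcohol masks the future C5 arm; the stereocenter (future C6) is not touched.

Step 2
Reactants: 2 methyl (R)-3-[(tert-butyldimethylsilyl)oxy]-2-methylpropanoate
Product: 3 (R)-3-[(tert-butyldimethylsilyl)oxy]-2-methylpropanal
Conditions: i-Bu2AlH (1.05 equiv), CH2Cl2, −78 °C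
Reagents that add atoms: none
Why: Partial reduction of the ester through the tetrahedral aluminium hemiacetal, which is stable at −78 °C; the α-methyl aldehyde is configurationally stable if kept cold and used directly.

Step 3
Reactants: 3 (R)-3-[(tert-butyldimethylsilyl)oxy]-2-methylpropanal
Product: 4 (S)-tert-butyl[(4,4-dibromo-2-methylbut-3-en-1-yl)oxy]dimethylsilane
Conditions: CBr4, PPh3, 2,6-lutidine, CH2Cl2, 0 °C
Reagents that add atoms: carbon tetrabromide, BrC(Br)(Br)Br
Why: Corey–Fuchs dibromoolefination (Wittig reaction of Ph3P=CBr2 made in the flask) under buffered, non-basic conditions that leave the α-stereocenter alone; the descriptor changes from R to S only through CIP priorities.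

Step 4
Reactants: 4 (S)-tert-butyl[(4,4-dibromo-2-methylbut-3-en-1-yl)oxy]dimethylsilane
Product: 6 (S)-tert-butyldimethyl[(2-methylpent-3-yn-1-yl)oxy]silane, via lithium acetylide 5 (not isolated)
Conditions: n-BuLi (2.1 equiv), THF, −78 °C; then MeI, −78 °C to rt
Reagents that add atoms: iodomethane, CI
Why: Second stage of the Corey–Fuchs sequence (halogen–lithium exchange, 1,2-shift, deprotonation) gives the acetylide, which is methylated in the same flask; the propargylic C–H is not acidic enough to be touched.

Step 5
Reactants: 6 (S)-tert-butyldimethyl[(2-methylpent-3-yn-1-yl)oxy]silane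
Product: 8 (S,E)-tert-butyl[(4-iodo-2-methylpent-3-en-1-yl)oxy]dimethylsilane, via alkenylzirconocene chloride 7 (not isolated)
Conditions: Cp2Zr(H)Cl (2 equiv), THF, 50 °C; then I2, 0 °C
Reagents that add atoms: iodine, II
Why: Syn hydrozirconation of the internal alkyne; with excess hydride and warming the metal settles on the less hindered, methyl-bearing carbon (C8), away from the branched C6. Iodinolysis with retention then gives the (E)-iodide with H7 and iodine cis.

Step 6
Reactants: 8 (S,E)-tert-butyl[(4-iodo-2-methylpent-3-en-1-yl)oxy]dimethylsilane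
Product: 9 (S,E)-4-iodo-2-methylpent-3-en-1-ol
Conditions: Bu4NF, THF, 0 °C to rt
Reagents that add atoms: none
Why: Fluoride cleavage of the silyl ether; the vinyl iodide and the stereocenter are inert to fluoride.

Step 7
Reactants: 9 (S,E)-4-iodo-2-methylpent-3-en-1-ol
Product: 10 (S,E)-4-iodo-2-methylpent-3-enal
Conditions: Dess–Martin periodinane, NaHCO3, CH2Cl2, 0 °C; crude product used at once
Reagents that add atoms: none
Why: Buffered Dess–Martin oxidation is the mildest access to an α-branched β,γ-unsaturated aldehyde; keeping it cold and using it immediately should avoid enolisation at C6 and migration of the double bond.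

Step 8
Reactants: 11 methyl 2-[bis(2,2,2-trifluoroethoxy)phosphoryl]acetate
Product: 13 methyl 2-[bis(2,2,2-trifluoroethoxy)phosphoryl]butanoate, via sodium enolate 12 (not isolated)
Conditions: NaH, THF/DMF, 0 °C; then EtI, rt
Reagents that add atoms: iodoethane, CCI
Why: C-alkylation of the doubly stabilised phosphonoacetate anion; the monoethylated product is less acidic and more hindered, which should limit dialkylation.

Step 9
Reactants: 10 (S,E)-4-iodo-2-methylpent-3-enal; 13 methyl 2-[bis(2,2,2-trifluoroethoxy)phosphoryl]butanoate
Product: 15 methyl (2Z,4R,5E)-2-ethyl-6-iodo-4-methylhepta-2,5-dienoate, via potassium phosphonate 14 (not isolated)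
Conditions: 13, KN(SiMe3)2, 18-crown-6, THF, −78 °C; then 10, −78 °C
Reagents that add atoms: none
Why: Still–Gennari variant of the Horner–Wadsworth–Emmons reaction: with the trifluoroethyl phosphonate and a dissociated potassium counterion, elimination from the kinetic adduct outruns equilibration and places the ester cis to C6, giving the (Z)-trisubstituted C4=C5 alkene. The preformed, weakly basic anion at −78 °C should not enolise 10; the descriptor changes from S to R only through CIP priorities.

Step 10
Reactants: 15 methyl (2Z,4R,5E)-2-ethyl-6-iodo-4-methylhepta-2,5-dienoate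
Product: 16 (2Z,4R,5E)-2-ethyl-6-iodo-4-methylhepta-2,5-dien-1-ol
Conditions: i-Bu2AlH (2.2 equiv), CH2Cl2, −78 °C
Reagents that add atoms: none
Why: 1,2-Reduction of the enoate to the allylic alcohol; the vinyl iodide and the alkene geometries are not affected at −78 °C.

Step 11
Reactants: 16 (2Z,4R,5E)-2-ethyl-6-iodo-4-methylhepta-2,5-dien-1-ol; 17 methyl 2-(triphenyl-λ5-phosphanylidene)propanoate
Product: 19 methyl (2E,4Z,6R,7E)-4-ethyl-8-iodo-2,6-dimethylnona-2,4,7-trienoate, via (Z)-enal 18 (not isolated)
Conditions: MnO2 (excess), 17, CH2Cl2, rt to 40 °C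
Reagents that add atoms: none
Why: Tandem allylic oxidation and Wittig olefination: the isomerisable (Z)-enal is trapped by the stabilised ylide as it forms, so it has little time to relax to the (E)-enal. The stabilised α-methyl ylide gives the (2E)-enoate under thermodynamic control of the oxaphosphetane.

Step 12
Reactants: 20 (2E,4E)-5-phenylpenta-2,4-dienal
Product: 21 [(1E,3E)-hexa-1,3-dien-5-yn-1-yl]benzene
Conditions: TMSCHN2, n-BuLi, THF, −78 °C; then 20, −78 °C to rt
Reagents that add atoms: (trimethylsilyl)diazomethane, C[Si](C)(C)C=[N+]=[N-]
Why: Colvin homologation: 1,2-addition of the lithiated diazo reagent, Peterson-type loss of silanolate, loss of N2 and 1,2-hydrogen shift of the alkylidene carbene give the terminal alkyne without touching the (E,E)-diene.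

Step 13
Reactants: 21 [(1E,3E)-hexa-1,3-dien-5-yn-1-yl]benzene; 19 methyl (2E,4Z,6R,7E)-4-ethyl-8-iodo-2,6-dimethylnona-2,4,7-trienoate
Product: 23 methyl (2E,4Z,6S,7E,9E,11E,13E)-4-ethyl-2,6,8,10-tetramethyl-14-phenyltetradeca-2,4,7,9,11,13-hexaenoate, via alkenylalane 22 (not isolated)
Conditions: 21, Me3Al, Cp2ZrCl2 (cat.), CH2Cl2, 0 °C to rt; volatiles removed in vacuo; then 19, ZnCl2 (cat.), Pd(PPh3)4 (cat.), THF, rt, dark
Reagents that add atoms: trimethylaluminium, C[Al](C)C
Why: Zirconium-catalysed syn carboalumination puts methyl on C10 and aluminium on C9, which fixes the (9E) alkene. The Negishi-type cross-coupling joins C8 and C9 with retention at both alkene carbons, and the ester tolerates the alkenylmetal at rt; the descriptor changes from R to S only through CIP priorities.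

Step 14
Reactants: 23 methyl (2E,4Z,6S,7E,9E,11E,13E)-4-ethyl-2,6,8,10-tetramethyl-14-phenyltetradeca-2,4,7,9,11,13-hexaenoate
Product: 24 methyl (1R,3aR,4R,5S,7aS)-3-ethyl-1,4,5,7-tetramethyl-5-[(1E,3E)-4-phenylbuta-1,3-dien-1-yl]-3a,4,5,7a-tetrahydro-1H-indene-4-carboxylate
Conditions: toluene (degassed), BHT (cat.), 100 °C, sealed tube, dark
Reagents that add atoms: none
Why: Thermal type 1 intramolecular Diels–Alder reaction: a concerted, asynchronous, suprafacial [4+2] addition of the (7E,9E)-diene C7–C10 to the (2E)-enoate C2=C3, in which the C3–C7 bond leads and the C2–C10 bond between the two fully substituted carbons lags; the closest known reaction type is the cyclisation of (E)-1,3,8-nonatrienes with an ester at the dienophile terminus to trans-fused bicyclo[4.3.0]nonenes. Ring B is closed by the cycloaddition itself through both new bonds, and ring A is closed by the C3–C7 bond across the three-atom tether C4=C5–C6, whose (4Z) geometry holds C3 and C6 on the same side and removes two rotors. The relative configuration of C2 and C3 follows from the (2E) dienophile and that of C7 and C10 from the (7E,9E) diene. The diene face is chosen by C6: allylic 1,3-strain with the C8 methyl keeps H6 in the diene plane, so the tether descends from one face and the C6 methyl points to the other, which makes that methyl cis to H7. The trans ring fusion and the cis relation of the ester to the C10 dienyl arm need the ester-endo, tether-exo arrangement, which the (E)-β-substituted ester and the advanced C3–C7 bonding should favour. Only the C7–C10 diene can be reached through a three-atom tether, so the outer diene C11–C14 stays untouched. The twisted (2E,4Z)-dienoate cannot easily reach the planar s-cis geometry that a 1,5-hydrogen shift from C6 would need, which should keep that escape slow at 100 °C. The descriptor at C6 changes from S to R only through CIP priorities.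

Step 15
Reactants: 24 methyl (1R,3aR,4R,5S,7aS)-3-ethyl-1,4,5,7-tetramethyl-5-[(1E,3E)-4-phenylbuta-1,3-dien-1-yl]-3a,4,5,7a-tetrahydro-1H-indene-4-carboxylate
Product: 26 (1R,3aR,4R,5S,7aS)-3-ethyl-1,4,5,7-tetramethyl-5-[(1E,3E)-4-phenylbuta-1,3-dien-1-yl]-3a,4,5,7a-tetrahydro-1H-indene-4-carboxylic acid (22-nor-zyggomphic acid B), via lithium carboxylate 25 (not isolated)
Conditions: n-PrSLi, HMPA, rt; then aqueous HCl
Reagents that add atoms: none
Why: SN2 dealkylation of the methyl ester by thiolate at the unhindered methyl carbon, which avoids attack at the carbonyl flanked by two quaternary carbons; no stereocenter is α-enolisable and the unactivated dienes do not accept thiolate.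

## Compound list

1 | methyl (R)-3-hydroxy-2-methylpropanoate | OC[C@@H](C)C(=O)OC | starting material
2 | methyl (R)-3-[(tert-butyldimethylsilyl)oxy]-2-methylpropanoate | CC(C)(C)[Si](C)(C)OC[C@@H](C)C(=O)OC | intermediate
3 | (R)-3-[(tert-butyldimethylsilyl)oxy]-2-methylpropanal | CC(C)(C)[Si](C)(C)OC[C@@H](C)C=O | intermediate
4 | (S)-tert-butyl[(4,4-dibromo-2-methylbut-3-en-1-yl)oxy]dimethylsilane | CC(C)(C)[Si](C)(C)OC[C@@H](C)C=C(Br)Br | intermediate
5 | lithium (S)-4-[(tert-butyldimethylsilyl)oxy]-3-methylbut-1-yn-1-ide | CC(C)(C)[Si](C)(C)OC[C@@H](C)C#C[Li] | intermediate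
6 | (S)-tert-butyldimethyl[(2-methylpent-3-yn-1-yl)oxy]silane | CC(C)(C)[Si](C)(C)OC[C@@H](C)C#CC | intermediate
7 | chlorobis(cyclopentadienyl)[(2E,4S)-5-[(tert-butyldimethylsilyl)oxy]-4-methylpent-2-en-2-yl]zirconium | CC(C)(C)[Si](C)(C)OC[C@@H](C)/C=C(\C)[Zr](Cl)(C1C=CC=C1)C1C=CC=C1 | intermediate
8 | (S,E)-tert-butyl[(4-iodo-2-methylpent-3-en-1-yl)oxy]dimethylsilane | CC(C)(C)[Si](C)(C)OC[C@@H](C)/C=C(\C)I | intermediate
9 | (S,E)-4-iodo-2-methylpent-3-en-1-ol | OC[C@@H](C)/C=C(\C)I | intermediate
10 | (S,E)-4-iodo-2-methylpent-3-enal | O=C[C@@H](C)/C=C(\C)I | intermediate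
11 | methyl 2-[bis(2,2,2-trifluoroethoxy)phosphoryl]acetate | COC(=O)CP(=O)(OCC(F)(F)F)OCC(F)(F)F | starting material
12 | sodium salt of methyl 2-[bis(2,2,2-trifluoroethoxy)phosphoryl]acetate | [Na+].COC(=O)[CH-]P(=O)(OCC(F)(F)F)OCC(F)(F)F | intermediate
13 | methyl 2-[bis(2,2,2-trifluoroethoxy)phosphoryl]butanoate (racemic) | CCC(C(=O)OC)P(=O)(OCC(F)(F)F)OCC(F)(F)F | intermediate
14 | potassium salt of methyl 2-[bis(2,2,2-trifluoroethoxy)phosphoryl]butanoate | [K+].CC[C-](C(=O)OC)P(=O)(OCC(F)(F)F)OCC(F)(F)F | intermediate
15 | methyl (2Z,4R,5E)-2-ethyl-6-iodo-4-methylhepta-2,5-dienoate | COC(=O)/C(CC)=C\[C@@H](C)/C=C(\C)I | intermediate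
16 | (2Z,4R,5E)-2-ethyl-6-iodo-4-methylhepta-2,5-dien-1-ol | OC/C(CC)=C\[C@@H](C)/C=C(\C)I | intermediate
17 | methyl 2-(triphenyl-λ5-phosphanylidene)propanoate | COC(=O)C(C)=P(c1ccccc1)(c1ccccc1)c1ccccc1 | starting material
18 | (2Z,4R,5E)-2-ethyl-6-iodo-4-methylhepta-2,5-dienal | O=C/C(CC)=C\[C@@H](C)/C=C(\C)I | intermediate
19 | methyl (2E,4Z,6R,7E)-4-ethyl-8-iodo-2,6-dimethylnona-2,4,7-trienoate | COC(=O)/C(C)=C/C(CC)=C\[C@@H](C)/C=C(\C)I | intermediate
20 | (2E,4E)-5-phenylpenta-2,4-dienal | O=C/C=C/C=C/c1ccccc1 | starting material
21 | [(1E,3E)-hexa-1,3-dien-5-yn-1-yl]benzene | C#C/C=C/C=C/c1ccccc1 | intermediate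
22 | dimethyl[(1E,3E,5E)-2-methyl-6-phenylhexa-1,3,5-trien-1-yl]alumane | C[Al](C)/C=C(C)/C=C/C=C/c1ccccc1 | intermediate
23 | methyl (2E,4Z,6S,7E,9E,11E,13E)-4-ethyl-2,6,8,10-tetramethyl-14-phenyltetradeca-2,4,7,9,11,13-hexaenoate | COC(=O)/C(C)=C/C(CC)=C\[C@@H](C)/C=C(C)/C=C(C)/C=C/C=C/c1ccccc1 | intermediate
24 | methyl (1R,3aR,4R,5S,7aS)-3-ethyl-1,4,5,7-tetramethyl-5-[(1E,3E)-4-phenylbuta-1,3-dien-1-yl]-3a,4,5,7a-tetrahydro-1H-indene-4-carboxylate | CCC1=C[C@@H](C)[C@@H]2C(C)=C[C@](C)(/C=C/C=C/c3ccccc3)[C@](C)(C(=O)OC)[C@@H]12 | intermediate
25 | lithium (1R,3aR,4R,5S,7aS)-3-ethyl-1,4,5,7-tetramethyl-5-[(1E,3E)-4-phenylbuta-1,3-dien-1-yl]-3a,4,5,7a-tetrahydro-1H-indene-4-carboxylate | [Li+].CCC1=C[C@@H](C)[C@@H]2C(C)=C[C@](C)(/C=C/C=C/c3ccccc3)[C@](C)(C(=O)[O-])[C@@H]12 | intermediate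
26 | (1R,3aR,4R,5S,7aS)-3-ethyl-1,4,5,7-tetramethyl-5-[(1E,3E)-4-phenylbuta-1,3-dien-1-yl]-3a,4,5,7a-tetrahydro-1H-indene-4-carboxylic acid (22-nor-zyggomphic acid B) | CCC1=C[C@@H](C)[C@@H]2C(C)=C[C@](C)(/C=C/C=C/c3ccccc3)[C@](C)(C(=O)O)[C@@H]12 | target

## Step count and least certain steps

Total step count: 15. Longest linear sequence: 13 steps (steps 1–7, 9–11 and 13–15, from 1); steps 8 and 12 prepare the two side components.

**Step 14 (key step).**
- What may go wrong: cyclisation through the ester-exo arrangement would give the cis-fused diastereomer, because the thermal endo preference of an ester is small and the planar (4Z) tether forces a twisted transition state whose preference has to be taken on mechanistic grounds. The cycloaddition may also be slow, because both termini of the lagging bond become quaternary; prolonged heating would then allow polyene decomposition or a 1,5-hydrogen shift from C6.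
- Fallback: switch the dienophile from ester to aldehyde, which changes both the activation and the end game. Setting out from 23, reduction with i-Bu2AlH at −78 °C should give the hexaenol F1, and oxidation with MnO2 the hexaenal F2. As an α-methyl enal, F2 is a far stronger and more endo-selective dienophile and should cyclise near room temperature to the carbaldehyde F3. Pinnick oxidation (NaClO2, NaH2PO4, 2-methyl-2-butene, t-BuOH/water) then comes back to the route at 26, so the hindered ester cleavage of step 15 is not needed.

**Step 9 (with the aldehyde made in step 7).**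
- What may go wrong: enolisation of the β,γ-unsaturated aldehyde 10 under the basic olefination conditions would cause loss of configuration at C6 or migration of the C7=C8 bond into conjugation; Z selectivity with the α-ethyl phosphonate may also be incomplete.
- Fallback: reverse the polarity of the olefination so that C6–H is never α to a carbonyl. Setting out from 9, iodination (I2, PPh3, imidazole) should give the diiodide F4. Heating with PPh3 in MeCN gives the phosphonium iodide F5, since only the primary iodide is displaced. Deprotonation with NaN(SiMe3)2 gives the non-stabilised ylide F6, and its Wittig reaction with commercial methyl 2-oxobutanoate at −78 °C is expected to favour the alkene with the ester cis to the new chain, as is usual for α-oxygenated ketones. This comes back to the route at 15.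

**Step 13.**
- What may go wrong: methyl transfer from residual Me3Al to 19, incomplete regiocontrol in the carboalumination of the conjugated dienyne, or isomerisation of the (4Z) alkene or of the skipped C6 position in the Lewis acidic organometallic mixture.
- Fallback: separate the two events and use an isolable boron nucleophile. Setting out from 21, carboalumination as before and quenching of 22 with 2-isopropoxy-4,4,5,5-tetramethyl-1,3,2-dioxaborolane should give the trienylboronate F7, which can be purified. A Suzuki–Miyaura coupling of F7 with 19 (Pd(PPh3)4, aqueous K3PO4, THF, rt) comes back to the route at 23.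

**Step 15.**
- What may go wrong: the demethylation may be sluggish, or the thiolate in a dipolar solvent may cause isomerisation or addition in the diene arm.
- Fallback: free the acid before the skeleton is built, while the ester is still unhindered. Setting out from 23, saponification with LiOH in THF/MeOH/water at rt and work-up with aqueous HCl should give the hexaenoic acid F8. Heating F8 as in step 14 should give 26 directly, so the cycloaddition becomes the last step; this comes back to the route at 26.

## Further compounds

F1 | step 14 | (2E,4Z,6S,7E,9E,11E,13E)-4-ethyl-2,6,8,10-tetramethyl-14-phenyltetradeca-2,4,7,9,11,13-hexaen-1-ol | OC/C(C)=C/C(CC)=C\[C@@H](C)/C=C(C)/C=C(C)/C=C/C=C/c1ccccc1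
F2 | step 14 | (2E,4Z,6S,7E,9E,11E,13E)-4-ethyl-2,6,8,10-tetramethyl-14-phenyltetradeca-2,4,7,9,11,13-hexaenal | O=C/C(C)=C/C(CC)=C\[C@@H](C)/C=C(C)/C=C(C)/C=C/C=C/c1ccccc1
F3 | step 14 | (1R,3aR,4R,5S,7aS)-3-ethyl-1,4,5,7-tetramethyl-5-[(1E,3E)-4-phenylbuta-1,3-dien-1-yl]-3a,4,5,7a-tetrahydro-1H-indene-4-carbaldehyde | CCC1=C[C@@H](C)[C@@H]2C(C)=C[C@](C)(/C=C/C=C/c3ccccc3)[C@](C)(C=O)[C@@H]12
F4 | step 9 | (2S,3E)-1,4-diiodo-2-methylpent-3-ene | IC[C@@H](C)/C=C(\C)I
F5 | step 9 | [(2S,3E)-4-iodo-2-methylpent-3-en-1-yl]triphenylphosphonium iodide | [I-].c1ccccc1[P+](c1ccccc1)(c1ccccc1)C[C@@H](C)/C=C(\C)I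
F6 | step 9 | [(2S,3E)-4-iodo-2-methylpent-3-en-1-ylidene]triphenyl-λ5-phosphane | c1ccccc1P(c1ccccc1)(c1ccccc1)=C[C@@H](C)/C=C(\C)I
F7 | step 13 | 4,4,5,5-tetramethyl-2-[(1E,3E,5E)-2-methyl-6-phenylhexa-1,3,5-trien-1-yl]-1,3,2-dioxaborolane | CC1(C)OB(/C=C(C)/C=C/C=C/c2ccccc2)OC1(C)C
F8 | step 15 | (2E,4Z,6S,7E,9E,11E,13E)-4-ethyl-2,6,8,10-tetramethyl-14-phenyltetradeca-2,4,7,9,11,13-hexaenoic acid | OC(=O)/C(C)=C/C(CC)=C\[C@@H](C)/C=C(C)/C=C(C)/C=C/C=C/c1ccccc1
A1 | alternative 1 | [(1E,3E,5E,7E,9R)-5,7,9-trimethylundeca-1,3,5,7,10-pentaen-1-yl]benzene | C=C[C@@H](C)/C=C(C)/C=C(C)/C=C/C=C/c1ccccc1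
A2 | alternative 1 | methyl (2E)-2-methyl-4-methylidenehex-2-enoate | COC(=O)/C(C)=C/C(=C)CC
A3 | alternative 1 | methyl 6-(but-1-en-2-yl)-5-[(2R)-but-3-en-2-yl]-1,2,4-trimethyl-2-[(1E,3E)-4-phenylbuta-1,3-dien-1-yl]cyclohex-3-ene-1-carboxylate, ring configuration as in 24 | C=C[C@@H](C)[C@@H]1C(C)=C[C@](C)(/C=C/C=C/c2ccccc2)[C@](C)(C(=O)OC)[C@H]1C(=C)CC
A4 | alternative 2 | methyl (2E,4R,6S,7E,9E,11E,13E)-4-ethyl-2,6,8,10-tetramethyl-5-oxo-14-phenyltetradeca-2,7,9,11,13-pentaenoate | COC(=O)/C(C)=C/[C@@H](CC)C(=O)[C@@H](C)/C=C(C)/C=C(C)/C=C/C=C/c1ccccc1
A5 | alternative 2 | methyl 3-ethyl-1,4,5,7-tetramethyl-2-oxo-5-[(1E,3E)-4-phenylbuta-1,3-dien-1-yl]-2,3,3a,4,5,7a-hexahydro-1H-indene-4-carboxylate, ring configuration as in 24 | CC[C@H]1C(=O)[C@@H](C)[C@@H]2C(C)=C[C@](C)(/C=C/C=C/c3ccccc3)[C@](C)(C(=O)OC)[C@@H]12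
A6 | alternative 3 | trans-fused 5-ethyl-1,4,7-trimethyl-1-[(1E,3E,5E)-2-methyl-6-phenylhexa-1,3,5-trien-1-yl]-4,4a,7,7a-tetrahydrocyclopenta[c]pyran-3(1H)-one | CCC1=C[C@@H](C)[C@@H]2[C@@](C)(/C=C(C)/C=C/C=C/c3ccccc3)OC(=O)[C@H](C)[C@@H]12
A7 | alternative 3 | trans-fused {[5-ethyl-1,4,7-trimethyl-1-[(1E,3E,5E)-2-methyl-6-phenylhexa-1,3,5-trien-1-yl]-1,4a,7,7a-tetrahydrocyclopenta[c]pyran-3-yl]oxy}trimethylsilane | CCC1=C[C@@H](C)[C@@H]2[C@@](C)(/C=C(C)/C=C/C=C/c3ccccc3)OC(O[Si](C)(C)C)=C(C)[C@@H]12
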